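**Retrosynthetic overview**
1. The ester is formed late by acylating the axial 3-OH of the bicyclic core with (2E,4E,6S)-6-methylocta-2,4-dienoic acid, made from (S)-2-methylbutan-1-ol by a vinylogous Horner–Wadsworth–Emmons reaction; C3 is first brought to the natural configuration by oxidation and reduction.
2. The strategy rests on ring B (C5, C6=C7–OH, C8=O, C9=C10): it is a guaiacol dearomatised at its methyl-bearing para carbon C5, the carbon to which C4 of ring A is bonded, so C4–C5 is the key disconnection.
3. Key step: the para carbon C5 of a 9-chlorophenol attacks C4 of a trans-3,4-epoxide on the C10 side chain; this closes ring A (C1–C5, C10), sets C4 and C5, and releases the C8 dienone and the 3-OH.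
4. The phenol precursor comes from creosol: chlorination ortho to OH (blocks C9), silylation, bromination para to OMe, Grignard/ethylene oxide, oxidation, (E)-propenyllithium addition, Sharpless kinetic-resolution epoxidation, O-silylation, aryl desilylation.
5. Ring order: ring B is the arene of creosol, ring A is formed in the key step; hydrodechlorination, C3 inversion, esterification and acid deprotection follow.

Key step: step 10

Remark: eremophilane numbering is used for the bicyclic compounds (ring A = C1–C5 + C10, ring B = C5–C10); ring A is treated as the chair with the C5 methyl axial, which the near-planar dienone ring enforces.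

**Step 1**
Reactants: 1 creosol (2-methoxy-4-methylphenol)
Product: 2 2-chloro-6-methoxy-4-methylphenol
Conditions: SO2Cl2 (1.05 equiv), iBu2NH (10 mol%), toluene, 0 °C → rt
Reagents that add atoms: sulfuryl chloride, O=S(=O)(Cl)Cl
Why: Amine-catalysed electrophilic aromatic chlorination, in which the N-chloroamine formed from SO2Cl2 is delivered by hydrogen bonding to the position ortho to the phenolic OH, the only free site the hydroxyl activates because its para position carries the methyl group.

**Step 2**
Reactants: 2 2-chloro-6-methoxy-4-methylphenol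
Product: 3 (2-chloro-6-methoxy-4-methylphenoxy)triisopropylsilane
Conditions: TIPSCl, imidazole, DMF, rt → 40 °C
Reagents that add atoms: chlorotriisopropylsilane, CC(C)[Si](Cl)(C(C)C)C(C)C
Why: Silyl ether formation on the phenol, which masks the acidic OH for the organometallic steps and rules out ipso or benzylic bromination through a quinone methide in step 3.

**Step 3**
Reactants: 3 (2-chloro-6-methoxy-4-methylphenoxy)triisopropylsilane
Product: 4 (3-bromo-2-chloro-6-methoxy-4-methylphenoxy)triisopropylsilane (bromine between the chlorine and the ring methyl)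
Conditions: NBS, MeCN, 0 °C → rt
Reagents that add atoms: N-bromosuccinimide, O=C1CCC(=O)N1Br
Why: Electrophilic aromatic bromination in which, with every position ortho or para to the silyloxy group occupied, the methoxy group directs bromine to its para position between the methyl and the chlorine (the substitution pattern of 5,6-dihalovanillins), while the site ortho to the methoxy group is shielded by the methoxy methyl pushed towards it by the neighbouring silyl ether.

**Step 4**
Reactants: 4 (3-bromo-2-chloro-6-methoxy-4-methylphenoxy)triisopropylsilane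
Product: 6 2-[2-chloro-4-methoxy-6-methyl-3-(triisopropylsilyloxy)phenyl]ethanol, via arylmagnesium bromide 5 (not isolated)
Conditions: Mg, LiCl, THF, rt; then CuI (10 mol%), ethylene oxide, −30 → 0 °C
Reagents that add atoms: ethylene oxide, C1CO1
Why: Grignard formation by magnesium insertion into the C–Br bond (the ortho-chloroarylmagnesium is stable to aryne formation at room temperature) followed by copper-catalysed SN2 opening of ethylene oxide, which adds C1 and C2 of ring A.

**Step 5**
Reactants: 6 2-[2-chloro-4-methoxy-6-methyl-3-(triisopropylsilyloxy)phenyl]ethanol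
Product: 7 2-[2-chloro-4-methoxy-6-methyl-3-(triisopropylsilyloxy)phenyl]acetaldehyde
Conditions: Dess–Martin periodinane, CH2Cl2, 0 °C → rt
Reagents that add atoms: none
Why: Dess–Martin oxidation of the primary alcohol stops cleanly at the arylacetaldehyde, whose two ortho substituents slow self-aldol condensation, and the aldehyde is used without purification.

**Step 6**
Reactants: 7 2-[2-chloro-4-methoxy-6-methyl-3-(triisopropylsilyloxy)phenyl]acetaldehyde
Product: 8 rac-(E)-1-[2-chloro-4-methoxy-6-methyl-3-(triisopropylsilyloxy)phenyl]pent-3-en-2-ol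
Conditions: (E)-1-bromopropene, t-BuLi (2 equiv), Et2O, −78 °C; then 7, −78 °C
Reagents that add atoms: (E)-1-bromoprop-1-ene, C/C=C/Br
Why: Bromine–lithium exchange with t-BuLi proceeds with retention of the E geometry and the alkenyllithium adds 1,2 to the aldehyde at −78 °C (carbonyl addition), giving the allylic alcohol as a racemate at C2.

**Step 7**
Reactants: 8 rac-(E)-1-[2-chloro-4-methoxy-6-methyl-3-(triisopropylsilyloxy)phenyl]pent-3-en-2-ol
Product: 9 (2R,3R,4R)-1-[2-chloro-4-methoxy-6-methyl-3-(triisopropylsilyloxy)phenyl]-3,4-epoxypentan-2-ol (erythro carbinol/epoxide, trans-epoxide)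
Conditions: Ti(OiPr)4 (10 mol%), D-(−)-DIPT (15 mol%), TBHP (0.5 equiv), 4 Å MS, CH2Cl2, −20 °C
Reagents that add atoms: tert-butyl hydroperoxide, CC(C)(C)OO
Why: Sharpless asymmetric epoxidation run as a kinetic resolution, in which with D-(−)-DIPT the (R)-carbinol is the fast-reacting enantiomer and is epoxidised on the face that gives the erythro trans-epoxy alcohol, so that C3 and C4 are set by the catalyst and C2 by the resolution while the (S)-enantiomer of 8 stays behind and is separated.

**Step 8**
Reactants: 9 (2R,3R,4R)-epoxy alcohol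
Product: 10 (2R,3S,4R)-2-(tert-butyldimethylsilyloxy)-1-[2-chloro-4-methoxy-6-methyl-3-(triisopropylsilyloxy)phenyl]-3,4-epoxypentane
Conditions: TBSCl, imidazole, DMF, rt
Reagents that add atoms: tert-butyldimethylsilyl chloride, CC(C)(C)[Si](C)(C)Cl
Why: Silyl ether formation with TBSCl/imidazole (not the Lewis-acidic TBSOTf, which can rearrange epoxy alcohols) protects O2 for the Lewis-acid step; the descriptor at C3 changes only because of CIP priorities.

**Step 9**
Reactants: 10 bis-silyl epoxide
Product: 11 2-chloro-6-methoxy-4-methyl-3-[(2R,3S,4R)-2-(tert-butyldimethylsilyloxy)-3,4-epoxypentyl]phenol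
Conditions: TBAF (1.05 equiv), AcOH (1.1 equiv), THF, 0 °C
Reagents that add atoms: none
Why: Fluoride-mediated desilylation, in which the aryl silyl ether with its phenoxide leaving group is cleaved far faster than the secondary alkyl TBS ether and the acetic acid buffer returns the phenol at once so that the epoxide is not exposed to a free phenoxide.

**Step 10**
Reactants: 11 chlorophenol epoxide
Product: 12 (4aS,5R,6S,7R)-7-(tert-butyldimethylsilyloxy)-1-chloro-6-hydroxy-3-methoxy-4a,5-dimethyl-5,6,7,8-tetrahydronaphthalen-2(4aH)-one (eremophilane locants: 9-Cl, 7-OMe, 8-one, 3-OH trans to 4-Me and cis to 2-OTBS, 4-Me cis to 5-Me)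
Conditions: BF3·OEt2 (0.3 equiv), CH2Cl2, −78 → −30 °C
Reagents that add atoms: none
Why: Proposed new method: BF3 coordination to the epoxide oxygen polarises the C4–O bond and the phenol attacks through its methyl-bearing para carbon C5 anti to the departing oxygen, after which loss of the phenolic proton from the oxocarbenium ion gives the C8 dienone that the C5 methyl cannot rearomatise; the closest known reaction types are the Lewis-acid epoxide–arene (Friedel–Crafts) cyclisation and the intramolecular para-C-alkylation of phenols by tethered electrophiles (aryl participation), merged here. Ring A (C1–C5, C10) closes by 6-endo-tet opening at the distal epoxide carbon C4, favoured over 5-exo attack at C3 because C3 carries the inductively deactivating C2 silyloxy group and because five-membered Friedel–Crafts closures are geometrically poor. C4 is set by stereospecific inversion of the trans-epoxide and C3 keeps its configuration, so the 3-OH ends trans to the 4-methyl. C5 is set by a chair-like transition state in which the C4 methyl is equatorial (exo to the arene) and the C2 silyloxy group is axial with only one syn-axial hydrogen, which places the C5 methyl cis to the C4 methyl. The step needs para (C5) over ortho (C9) attack, secured by the chlorine on C9 because ipso attack there cannot rearomatise by proton loss and Cl+ is a poor leaving group, and it needs C-alkylation only, which holds because the phenolic oxygen cannot reach the epoxide.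

**Step 11**
Reactants: 12 chloro dienone
Product: 13 (4aS,5R,6S,7R)-7-(tert-butyldimethylsilyloxy)-6-hydroxy-3-methoxy-4a,5-dimethyl-5,6,7,8-tetrahydronaphthalen-2(4aH)-one
Conditions: Pd(OAc)2 (5 mol%), XPhos (10 mol%), HCO2H, Et3N, DMF, 50 °C
Reagents that add atoms: none
Why: Palladium-catalysed transfer hydrodehalogenation, in which Pd(0) inserts into the activated C9–Cl bond of the α-chloro dienone, formate delivers hydride with loss of CO2 and reductive elimination gives C9–H, the homogeneous formate system leaving the dienone double bonds and the silyl ether untouched.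

**Step 12**
Reactants: 13 dechlorinated hydroxy dienone
Product: 14 (4aR,5R,7R)-7-(tert-butyldimethylsilyloxy)-3-methoxy-4a,5-dimethyl-7,8-dihydronaphthalene-2,6(4aH,5H)-dione (3-ketone)
Conditions: Dess–Martin periodinane, CH2Cl2, 0 °C → rt
Reagents that add atoms: none
Why: Dess–Martin oxidation of the secondary 3-OH under non-basic conditions gives the 3-ketone without epimerising C2 or C4, the 4-methyl already being in the favoured equatorial position.

**Step 13**
Reactants: 14 3-ketone
Product: 15 (4aS,5R,6R,7R)-7-(tert-butyldimethylsilyloxy)-6-hydroxy-3-methoxy-4a,5-dimethyl-5,6,7,8-tetrahydronaphthalen-2(4aH)-one (3-OH axial, cis to 4-Me and 5-Me, trans to 2-OTBS)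
Conditions: L-Selectride (1.1 equiv), THF, −78 °C
Reagents that add atoms: none
Why: Diastereoselective ketone reduction with a bulky hydride, in which the axial C5 methyl blocks the axial trajectory so that hydride attacks C3 equatorially from the face opposite both methyls and gives the axial 3-OH (the pattern of 2-oxo and 4-oxo steroid reductions), the saturated α-silyloxy ketone reacting before the cross-conjugated dienone whose β-carbons are fully substituted or neopentylic.

**Step 14**
Reactants: 16 (S)-2-methylbutan-1-ol
Product: 17 (S)-2-methylbutanal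
Conditions: TEMPO (10 mol%), PhI(OAc)2, CH2Cl2, rt
Reagents that add atoms: none
Why: TEMPO-catalysed oxidation with PhI(OAc)2 is mild and non-basic, so the α-stereocentre is not racemised, and the volatile aldehyde is carried on as a washed and dried solution.

**Step 15**
Reactants: 17 (S)-2-methylbutanal
Product: 18 ethyl (2E,4E,6S)-6-methylocta-2,4-dienoate
Conditions: triethyl 4-phosphonocrotonate, LiHMDS, THF, −78 → 0 °C
Reagents that add atoms: triethyl 4-phosphonocrotonate, CCOC(=O)/C=C/CP(=O)(OCC)OCC
Why: Vinylogous Horner–Wadsworth–Emmons olefination gives the (2E,4E)-dienoate, the new C4=C5 bond forming E as usual for stabilised phosphonates, and the low temperature keeps the α-stereocentre of the aldehyde intact.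

**Step 16**
Reactants: 18 ethyl (2E,4E,6S)-6-methylocta-2,4-dienoate
Product: 19 (2E,4E,6S)-6-methylocta-2,4-dienoic acid
Conditions: LiOH, THF/MeOH/H2O, rt; then aq. HCl to pH 3
Reagents that add atoms: lithium hydroxide, [Li+].[OH-]
Why: Saponification of the ethyl ester and acidification gives the dienoic acid without touching the remote C6 stereocentre.

**Step 17**
Reactants: 19 (2E,4E,6S)-6-methylocta-2,4-dienoic acid; 15 axial 3-alcohol
Product: 21 (2E,4E,6S)-6-methylocta-2,4-dienoate of 15 at O3 (2-OTBS and 7-OMe retained), via mixed anhydride 20 (not isolated)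
Conditions: 2,4,6-trichlorobenzoyl chloride, Et3N, toluene, rt; then 15, DMAP, toluene, 40 °C
Reagents that add atoms: none
Why: Yamaguchi esterification, in which DMAP attacks the mixed anhydride at the less hindered dienoyl carbonyl and the acylpyridinium acylates the axial 3-OH with retention at C3, the 2-OH being silylated.

**Step 18**
Reactants: 21 silylated ester
Product: 23 Septeremophilane G, via C2-hydroxy methyl enol ether 22 (not isolated)
Conditions: 3 M aq. HCl, THF, rt → 40 °C
Reagents that add atoms: water, O
Why: Acid hydrolysis first cleaves the TBS ether and then the methyl enol ether (C6 protonation, water addition at C7, loss of methanol) to the diosphenol, the enolised 7,8-diketone, while the trans-diaxial 2-OH/3-ester arrangement prevents acyl migration.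

**Compound list**
1 | creosol (2-methoxy-4-methylphenol) | COc1cc(C)ccc1O | starting material
2 | 2-chloro-6-methoxy-4-methylphenol | COc1cc(C)cc(Cl)c1O | intermediate
3 | (2-chloro-6-methoxy-4-methylphenoxy)triisopropylsilane | COc1cc(C)cc(Cl)c1O[Si](C(C)C)(C(C)C)C(C)C | intermediate
4 | (3-bromo-2-chloro-6-methoxy-4-methylphenoxy)triisopropylsilane | COc1cc(C)c(Br)c(Cl)c1O[Si](C(C)C)(C(C)C)C(C)C | intermediate
5 | [2-chloro-4-methoxy-6-methyl-3-(triisopropylsilyloxy)phenyl]magnesium bromide | COc1cc(C)c([Mg]Br)c(Cl)c1O[Si](C(C)C)(C(C)C)C(C)C | intermediate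
6 | 2-[2-chloro-4-methoxy-6-methyl-3-(triisopropylsilyloxy)phenyl]ethanol | COc1cc(C)c(CCO)c(Cl)c1O[Si](C(C)C)(C(C)C)C(C)C | intermediate
7 | 2-[2-chloro-4-methoxy-6-methyl-3-(triisopropylsilyloxy)phenyl]acetaldehyde | COc1cc(C)c(CC=O)c(Cl)c1O[Si](C(C)C)(C(C)C)C(C)C | intermediate
8 | rac-(E)-1-[2-chloro-4-methoxy-6-methyl-3-(triisopropylsilyloxy)phenyl]pent-3-en-2-ol | C/C=C/C(O)Cc1c(C)cc(OC)c(O[Si](C(C)C)(C(C)C)C(C)C)c1Cl | intermediate
9 | (2R,3R,4R)-1-[2-chloro-4-methoxy-6-methyl-3-(triisopropylsilyloxy)phenyl]-3,4-epoxypentan-2-ol | C[C@H]1O[C@@H]1[C@H](O)Cc1c(C)cc(OC)c(O[Si](C(C)C)(C(C)C)C(C)C)c1Cl | intermediate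
10 | (2R,3S,4R)-2-(tert-butyldimethylsilyloxy)-1-[2-chloro-4-methoxy-6-methyl-3-(triisopropylsilyloxy)phenyl]-3,4-epoxypentane | C[C@H]1O[C@@H]1[C@H](O[Si](C)(C)C(C)(C)C)Cc1c(C)cc(OC)c(O[Si](C(C)C)(C(C)C)C(C)C)c1Cl | intermediate
11 | 2-chloro-6-methoxy-4-methyl-3-[(2R,3S,4R)-2-(tert-butyldimethylsilyloxy)-3,4-epoxypentyl]phenol (key-step precursor) | C[C@H]1O[C@@H]1[C@H](O[Si](C)(C)C(C)(C)C)Cc1c(Cl)c(O)c(OC)cc1C | intermediate
12 | (4aS,5R,6S,7R)-7-(tert-butyldimethylsilyloxy)-1-chloro-6-hydroxy-3-methoxy-4a,5-dimethyl-5,6,7,8-tetrahydronaphthalen-2(4aH)-one (key-step product) | O[C@@H]1[C@H](O[Si](C)(C)C(C)(C)C)CC2=C(Cl)C(=O)C(OC)=C[C@]2(C)[C@H]1C | intermediate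
13 | (4aS,5R,6S,7R)-7-(tert-butyldimethylsilyloxy)-6-hydroxy-3-methoxy-4a,5-dimethyl-5,6,7,8-tetrahydronaphthalen-2(4aH)-one | O[C@@H]1[C@H](O[Si](C)(C)C(C)(C)C)CC2=CC(=O)C(OC)=C[C@]2(C)[C@H]1C | intermediate
14 | (4aR,5R,7R)-7-(tert-butyldimethylsilyloxy)-3-methoxy-4a,5-dimethyl-7,8-dihydronaphthalene-2,6(4aH,5H)-dione | O=C1[C@H](O[Si](C)(C)C(C)(C)C)CC2=CC(=O)C(OC)=C[C@]2(C)[C@H]1C | intermediate
15 | (4aS,5R,6R,7R)-7-(tert-butyldimethylsilyloxy)-6-hydroxy-3-methoxy-4a,5-dimethyl-5,6,7,8-tetrahydronaphthalen-2(4aH)-one | O[C@H]1[C@H](O[Si](C)(C)C(C)(C)C)CC2=CC(=O)C(OC)=C[C@]2(C)[C@H]1C | intermediate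
16 | (S)-2-methylbutan-1-ol | CC[C@H](C)CO | starting material
17 | (S)-2-methylbutanal | CC[C@H](C)C=O | intermediate
18 | ethyl (2E,4E,6S)-6-methylocta-2,4-dienoate | CC[C@H](C)/C=C/C=C/C(=O)OCC | intermediate
19 | (2E,4E,6S)-6-methylocta-2,4-dienoic acid | CC[C@H](C)/C=C/C=C/C(=O)O | intermediate
20 | (2E,4E,6S)-6-methylocta-2,4-dienoic 2,4,6-trichlorobenzoic anhydride | CC[C@H](C)/C=C/C=C/C(=O)OC(=O)c1c(Cl)cc(Cl)cc1Cl | intermediate
21 | (2E,4E,6S)-6-methylocta-2,4-dienoate of 15 at O3 (2-OTBS, 7-OMe) | CC[C@H](C)/C=C/C=C/C(=O)O[C@H]1[C@H](O[Si](C)(C)C(C)(C)C)CC2=CC(=O)C(OC)=C[C@]2(C)[C@H]1C | intermediate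
22 | 7-O-methyl ether of Septeremophilane G (2-OH free) | CC[C@H](C)/C=C/C=C/C(=O)O[C@H]1[C@H](O)CC2=CC(=O)C(OC)=C[C@]2(C)[C@H]1C | intermediate
23 | Septeremophilane G (2R,3R,4R,5S by eremophilane numbering) | CC[C@H](C)/C=C/C=C/C(=O)O[C@H]1[C@H](O)CC2=CC(=O)C(O)=C[C@]2(C)[C@H]1C | target

**Step count**
Total: 18 steps. Longest linear sequence: 15 steps (steps 1–13, 17, 18 from creosol); the acid branch is 3 steps (14–16).

**Steps most likely to fail**

Step 10 (bears the label "Proposed new method:"). The C–C bond formation itself is at risk. The activated epoxide may undergo hydride or alkyl shift to a carbonyl compound (Meinwald-type rearrangement), closure may run through a boat-like arrangement (wrong configuration at C5), or attack may occur at the chlorinated ortho carbon before the hindered, methyl-bearing para carbon reacts. The fallback uses known chemistry: base-mediated para-C-alkylation of a phenolate by a tethered cyclic sulfate (aryl-participation alkylation). It sets out from 8 and returns at 12. Kinetic resolution of 8 with L-(+)-DIPT, Ti(OiPr)4 and TBHP (about 0.6 equiv) would leave the (R)-allylic alcohol F1. TBSCl/imidazole would give its silyl ether F2. OsO4/NMO, adding anti to the allylic silyloxy group as is usual for allylic ethers, would give the (2R,3S,4R)-3,4-diol F3, whose two C–O bonds have the configuration of the epoxide in 11. SOCl2/Et3N would give the cyclic sulfite F4, and RuCl3 (cat.)/NaIO4 the cyclic sulfate F5. TBAF (1.0 equiv, THF, −78 → 0 °C, high dilution) would cleave the aryl silyl ether, and the phenoxide would alkylate through C5 at C4 with inversion to give the C3 hydrogen sulfate F6. Catalytic H2SO4 with water in THF would hydrolyse the sulfate ester to 12.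

Step 13. The facial selectivity of hydride delivery is at risk: attack anti to the axial 2-silyloxy group (from the methyl face) would regenerate the equatorial alcohol, and conjugate reduction of the dienone may compete. The fallback replaces reduction and acylation by a trans-diaxial epoxide opening. It sets out from 13 and returns at 22, the intermediate of step 18, so steps 13 and 17 are bypassed. TBAF would give the cis-2,3-diol F7. 1,1'-Thiocarbonyldiimidazole would give the cyclic thionocarbonate F8. Corey–Winter olefination (1,3-dimethyl-2-phenyl-1,3,2-diazaphospholidine, 40 °C) would give the Δ2-olefin F9. mCPBA, approaching anti to the axial C5 methyl, would give the 2,3-epoxide F10 with its oxygen on the face opposite the methyls. Heating F10 with an excess of acid 19 in toluene would open it trans-diaxially at C3, as 2α,3α-epoxy steroids open at C2, to give 22.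

Step 17. Acyl transfer to the axial 3-OH may be too slow, because it is syn-axial to the C5 methyl and flanked by the 4-methyl and the 2-silyloxy group; the activated dienoyl donor may isomerise or decompose meanwhile. The fallback builds the dienoate on the alcohol in two stages, setting out from 15 and returning at 21. Diethylphosphonoacetic acid with DCC, acylating through the small and very reactive phosphonoketene, would give the phosphonoacetate F11. Aldehyde 17 and (triphenylphosphoranylidene)acetaldehyde would give (S,E)-4-methylhex-2-enal F12. A LiCl/DBU Horner–Wadsworth–Emmons reaction of F11 with F12 would give 21.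

**Further compounds**
F1 | step 10 | (R,E)-1-[2-chloro-4-methoxy-6-methyl-3-(triisopropylsilyloxy)phenyl]pent-3-en-2-ol | C/C=C/[C@H](O)Cc1c(C)cc(OC)c(O[Si](C(C)C)(C(C)C)C(C)C)c1Cl
F2 | step 10 | TBS ether of F1 | C/C=C/[C@H](O[Si](C)(C)C(C)(C)C)Cc1c(C)cc(OC)c(O[Si](C(C)C)(C(C)C)C(C)C)c1Cl
F3 | step 10 | (2R,3S,4R)-2-(tert-butyldimethylsilyloxy)-1-arylpentane-3,4-diol | C[C@@H](O)[C@H](O)[C@H](O[Si](C)(C)C(C)(C)C)Cc1c(C)cc(OC)c(O[Si](C(C)C)(C(C)C)C(C)C)c1Cl
F4 | step 10 | 3,4-cyclic sulfite of F3 | C[C@H]1OS(=O)O[C@@H]1[C@H](O[Si](C)(C)C(C)(C)C)Cc1c(C)cc(OC)c(O[Si](C(C)C)(C(C)C)C(C)C)c1Cl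
F5 | step 10 | 3,4-cyclic sulfate of F3 | C[C@H]1OS(=O)(=O)O[C@@H]1[C@H](O[Si](C)(C)C(C)(C)C)Cc1c(C)cc(OC)c(O[Si](C(C)C)(C(C)C)C(C)C)c1Cl
F6 | step 10 | C3 hydrogen sulfate of 12 | OS(=O)(=O)O[C@@H]1[C@H](O[Si](C)(C)C(C)(C)C)CC2=C(Cl)C(=O)C(OC)=C[C@]2(C)[C@H]1C
F7 | step 13 | cis-2,3-diol from 13 | O[C@@H]1[C@H](O)CC2=CC(=O)C(OC)=C[C@]2(C)[C@H]1C
F8 | step 13 | 2,3-cyclic thionocarbonate of F7 | S=C3O[C@@H]1[C@H](O3)CC2=CC(=O)C(OC)=C[C@]2(C)[C@H]1C
F9 | step 13 | (4aS,5S)-3-methoxy-4a,5-dimethyl-5,8-dihydronaphthalen-2(4aH)-one (Δ2-olefin, eremophilane numbering) | C1=CCC2=CC(=O)C(OC)=C[C@]2(C)[C@H]1C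
F10 | step 13 | 2,3-epoxide of F9 with oxygen anti to the C5 methyl | O3[C@@H]1[C@H]3CC2=CC(=O)C(OC)=C[C@]2(C)[C@H]1C
F11 | step 17 | diethylphosphonoacetate of 15 at O3 | CCOP(=O)(OCC)CC(=O)O[C@H]1[C@H](O[Si](C)(C)C(C)(C)C)CC2=CC(=O)C(OC)=C[C@]2(C)[C@H]1C
F12 | step 17 | (S,E)-4-methylhex-2-enal | CC[C@H](C)/C=C/C=O
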